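The carbocycle is disconnected at C5–C4a and C8–C8a (chromene numbering). A silyl ynol ether (C4a≡C8a) is inserted in one operation into the acyl–C(quaternary) bond of 3-ethoxy-4,4-dimethylcyclobutenone, a strained ring absent from the target, made from dimethylketene and cleaved in this step. This nickel-catalysed [4+2] exploits the gem-dimethyl carbon C8 of the carbocycle, which blocks aromatisation and gives a cross-conjugated 3,5-diethoxy-4,4-dimethylcyclohexadienone with silicon marking C4a. Iodination, Z-selective coupling with a siloxane ring built on (R)-linalool, displacement of the C8a ethoxy by the tertiary alkoxide, hydrolysis and C-acylation with (R)-2-methylbutanoic acid complete the route.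

Key step: step 3

Remark: ring atoms are numbered as in 2H-chromene (O1, C2, C3, C4, C4a, C5 to C8, C8a); the pyran stereocentre is assumed to be configurationally stable at or below 25 °C (slow thermal oxa-6π ring opening), so every step after pyran closure is run at or below room temperature and without strong acid.

Step 1
Reactants: 1 isobutyryl chloride; 2 ethoxyacetylene
Product: 4 3-ethoxy-4,4-dimethylcyclobut-2-en-1-one, via dimethylketene 3 (not isolated)
Conditions: Et3N, Et2O, 0 °C to reflux
Reagents that add atoms: none
Why: Dehydrochlorination of 1 should give dimethylketene, whose ketene–alkyne [2+2] cycloaddition with the polarised ynol ether (ketene carbonyl carbon to the CH terminus) is the standard entry to 3-alkoxy-4,4-dialkylcyclobutenones.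

Step 2
Reactants: 2 ethoxyacetylene
Product: 6 (ethoxyethynyl)trimethylsilane, via lithium ethoxyacetylide 5 (not isolated)
Conditions: n-BuLi, THF, −78 °C; then Me3SiCl, −78 to 0 °C
Reagents that add atoms: chlorotrimethylsilane, C[Si](C)(C)Cl
Why: Deprotonation of the terminal alkyne and C-silylation of the acetylide is routine and should install the silicon that later marks C4a.

Step 3
Reactants: 4 3-ethoxy-4,4-dimethylcyclobut-2-en-1-one; 6 (ethoxyethynyl)trimethylsilane
Product: 7 3,5-diethoxy-4,4-dimethyl-2-(trimethylsilyl)cyclohexa-2,5-dien-1-one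
Conditions: Ni(cod)2 (10 mol %), PPh3 (20 mol %), toluene, 0 to 25 °C
Reagents that add atoms: none
Why: Proposed new method: zerovalent nickel should insert into the strained acyl–C(quaternary) bond of 4 (a nickelacyclopentenone in equilibrium with its η4-vinylketene form), the ynol ether should then insert into the Ni–acyl bond with its nucleophilic, silicon-bearing carbon bonding to the acyl carbon (the future C5–C4a bond), and C(sp2)–C(sp3) reductive elimination from the seven-membered nickelacycle should join the ethoxy-bearing carbon to the quaternary carbon (the future C8a–C8 bond). The closest known reaction type is the nickel-catalysed [4+2] benzannulation of cyclobutenones with alkynes to phenols, which has not been shown for a 4,4-dialkyl-3-alkoxycyclobutenone with an alkynyl ether. The six-membered carbocycle is closed by that reductive elimination, formally a [4+2] insertion of the alkyne into a C–C σ bond, and no stereocentre is created. The gem-dimethyl carbon cannot lose a proton, so the adduct cannot tautomerise to a phenol and should remain the cross-conjugated dienone. The step needs regioselective alkyne insertion, which the ynol ether polarisation and the bulk of SiMe3 (kept away from the quaternary carbon) both favour, and it must outrun the thermal electrocyclic pathway that would insert the alkyne on the other side of the carbonyl, which should not operate at or below 25 °C.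

Step 4
Reactants: 7 3,5-diethoxy-4,4-dimethyl-2-(trimethylsilyl)cyclohexa-2,5-dien-1-one
Product: 8 3,5-diethoxy-2-iodo-4,4-dimethylcyclohexa-2,5-dien-1-one
Conditions: ICl, CH2Cl2, −78 to 0 °C
Reagents that add atoms: iodine monochloride, ClI
Why: Electrophilic ipso-iododesilylation of the vinylsilane (attack at the silicon-bearing α-carbon, β-silyl and alkoxy stabilisation of the cation, loss of Me3SiCl) should place iodine only on the alkyne-derived carbon.

Step 5
Reactants: 9 (R)-linalool
Product: 10 (3R)-3-{[ethenyl(dimethyl)silyl]oxy}-3,7-dimethylocta-1,6-diene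
Conditions: Et3N, DMAP (cat.), CH2Cl2, 0 to 25 °C
Reagents that add atoms: chloro(dimethyl)vinylsilane, C=C[Si](C)(C)Cl
Why: O-silylation of the tertiary alcohol with a small chlorosilane should proceed without touching the C–O bond, so the (R) configuration of the chiral-pool alcohol is carried over.

Step 6
Reactants: 10 (3R)-3-{[ethenyl(dimethyl)silyl]oxy}-3,7-dimethylocta-1,6-diene
Product: 11 (5R)-2,2,5-trimethyl-5-(4-methylpent-3-en-1-yl)-2,5-dihydro-1,2-oxasilole
Conditions: Mo(=CHCMe2Ph)(=N-2,6-i-Pr2C6H3)[OCMe(CF3)2]2 (5 mol %), benzene, 25 °C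
Reagents that add atoms: none
Why: Silicon-tethered ring-closing metathesis of the two terminal alkenes should close the five-membered oxasilole, a temporary ring that fixes the cis geometry of the future C3=C4 alkene, the trisubstituted alkene being expected to react more slowly than the vinylsilane.

Step 7
Reactants: 8 3,5-diethoxy-2-iodo-4,4-dimethylcyclohexa-2,5-dien-1-one; 11 (5R)-2,2,5-trimethyl-5-(4-methylpent-3-en-1-yl)-2,5-dihydro-1,2-oxasilole
Product: 13 (2R)-7-ethoxy-2,8,8-trimethyl-2-(4-methylpent-3-en-1-yl)-2H-chromen-5(8H)-one, via alkenyl carbinol 12 (not isolated)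
Conditions: Pd(dba)2 (5 mol %), TBAF (2.2 equiv), THF, 25 °C; then KOt-Bu (20 mol %), THF, 0 °C
Reagents that add atoms: none
Why: Fluoride-promoted Hiyama coupling of the cyclic alkenylsiloxane with the vinyl iodide should retain the Z geometry and release the tertiary alkoxide, which should close the pyran by 6-endo conjugate addition–elimination at C8a, the only ethoxy-bearing carbon within reach; the C2–O bond is never broken, so C2 stays (R).

Step 8
Reactants: 13 (2R)-7-ethoxy-2,8,8-trimethyl-2-(4-methylpent-3-en-1-yl)-2H-chromen-5(8H)-one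
Product: 14 (2R)-2,8,8-trimethyl-2-(4-methylpent-3-en-1-yl)-2H-chromene-5,7(6H,8H)-dione
Conditions: LiOH, THF/H2O, 0 to 25 °C; then 0.5 M HCl to pH 5 at 0 °C
Reagents that add atoms: lithium hydroxide, [Li+].[OH-]
Why: Saponification of the vinylogous ethyl ester by conjugate addition–elimination should occur at C7, where ethoxide is expelled, rather than at C8a, where the poorer tertiary alkoxide leaving group makes addition reversible, and the vinylogous carboxylate formed resists further attack.

Step 9
Reactants: 14 (2R)-2,8,8-trimethyl-2-(4-methylpent-3-en-1-yl)-2H-chromene-5,7(6H,8H)-dione; 15 (R)-2-methylbutanoic acid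
Product: 17 (2R)-5-hydroxy-2,8,8-trimethyl-6-[(2R)-2-methylbutanoyl]-2-(4-methylpent-3-en-1-yl)-2H-chromen-7(8H)-one, via enol ester 16 (not isolated)
Conditions: DCC, DMAP (1.2 equiv), CH2Cl2, 0 to 25 °C
Reagents that add atoms: none
Why: Steglich O-acylation of the cyclic 1,3-dione followed by DMAP-mediated O-to-C acyl migration, the standard synthesis of 2-acylcyclohexane-1,3-diones, should place the acyl group on C6 (the only carbon between two carbonyls), and the (R) centre of the acid should survive these near-neutral conditions.

Compound list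
1 | isobutyryl chloride | CC(C)C(Cl)=O | starting material
2 | ethoxyacetylene (ethoxyethyne) | CCOC#C | starting material
3 | dimethylketene | CC(C)=C=O | intermediate
4 | 3-ethoxy-4,4-dimethylcyclobut-2-en-1-one | CCOC1=CC(=O)C1(C)C | intermediate
5 | lithium ethoxyacetylide | [Li]C#COCC | intermediate
6 | (ethoxyethynyl)trimethylsilane | CCOC#C[Si](C)(C)C | intermediate
7 | 3,5-diethoxy-4,4-dimethyl-2-(trimethylsilyl)cyclohexa-2,5-dien-1-one | CCOC1=CC(=O)C([Si](C)(C)C)=C(OCC)C1(C)C | intermediate
8 | 3,5-diethoxy-2-iodo-4,4-dimethylcyclohexa-2,5-dien-1-one | CCOC1=CC(=O)C(I)=C(OCC)C1(C)C | intermediate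
9 | (R)-linalool, (3R)-3,7-dimethylocta-1,6-dien-3-ol | O[C@](C)(CCC=C(C)C)C=C | starting material
10 | (3R)-3-{[ethenyl(dimethyl)silyl]oxy}-3,7-dimethylocta-1,6-diene | C=C[Si](C)(C)O[C@](C)(CCC=C(C)C)C=C | intermediate
11 | (5R)-2,2,5-trimethyl-5-(4-methylpent-3-en-1-yl)-2,5-dihydro-1,2-oxasilole | C[Si]1(C)O[C@](C)(CCC=C(C)C)C=C1 | intermediate
12 | 3,5-diethoxy-2-[(1Z,3R)-3-hydroxy-3,7-dimethylocta-1,6-dien-1-yl]-4,4-dimethylcyclohexa-2,5-dien-1-one | CCOC1=CC(=O)C(/C=C\[C@](C)(O)CCC=C(C)C)=C(OCC)C1(C)C | intermediate
13 | (2R)-7-ethoxy-2,8,8-trimethyl-2-(4-methylpent-3-en-1-yl)-2H-chromen-5(8H)-one | CCOC1=CC(=O)C2=C(O[C@](C)(CCC=C(C)C)C=C2)C1(C)C | intermediate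
14 | (2R)-2,8,8-trimethyl-2-(4-methylpent-3-en-1-yl)-2H-chromene-5,7(6H,8H)-dione (drawn as the diketo tautomer) | O=C1CC(=O)C2=C(O[C@](C)(CCC=C(C)C)C=C2)C1(C)C | intermediate
15 | (R)-2-methylbutanoic acid | CC[C@@H](C)C(=O)O | starting material
16 | (2R)-2,8,8-trimethyl-2-(4-methylpent-3-en-1-yl)-5-oxo-5,8-dihydro-2H-chromen-7-yl (2R)-2-methylbutanoate (the O5 enol ester would converge on the same product) | CC[C@@H](C)C(=O)OC1=CC(=O)C2=C(O[C@](C)(CCC=C(C)C)C=C2)C1(C)C | intermediate
17 | (2R)-5-hydroxy-2,8,8-trimethyl-6-[(2R)-2-methylbutanoyl]-2-(4-methylpent-3-en-1-yl)-2H-chromen-7(8H)-one | CC[C@@H](C)C(=O)C1=C(O)C2=C(O[C@](C)(CCC=C(C)C)C=C2)C(C)(C)C1=O | target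

Total step count: 9
Longest linear sequence: 6 steps (steps 1, 3, 4, 7, 8, 9)

Steps most likely to fail

Step 3 (Proposed new method). The alkyne may insert with reversed regiochemistry, the ynol ether may oligomerise at nickel, or reductive elimination at the quaternary carbon may stall. The fallback uses known ionic chemistry, sets out from 4 and returns at 8. Heating 4 in ethanol with a trace of NaOEt (electrocyclic opening to the vinylketene, trapping by the alcohol, conjugation) should give ethyl (E)-3-ethoxy-4-methylpent-2-enoate F1. Acylation of lithium ethoxyacetylide 5 by F1 with BF3·OEt2 at −78 °C should give (E)-1,5-diethoxy-6-methylhept-4-en-1-yn-3-one F2. Catalytic KOt-Bu in THF should then deprotonate the isopropyl methine (γ position) and close the ring by 6-endo-dig conjugate addition to the alkoxy ynone, giving 3,5-diethoxy-4,4-dimethylcyclohexa-2,5-dien-1-one F3. Because F3 has a mirror plane through the carbonyl and the gem-dimethyl carbon, mono-iodination with N-iodosuccinimide gives 8 whichever α-carbon reacts.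

Step 6. The metathesis may instead close onto the trisubstituted alkene (cyclopentene formation with loss of isobutene), or turn over slowly at the hindered vinylsilane. The fallback avoids the tether, sets out from 8 and 9 and returns at 13. A Heck reaction of 8 with (R)-linalool 9 (Pd(OAc)2, P(o-tol)3, Et3N, MeCN, 60 °C) should give 3,5-diethoxy-2-[(1E,3R)-3-hydroxy-3,7-dimethylocta-1,6-dien-1-yl]-4,4-dimethylcyclohexa-2,5-dien-1-one F4. Triplet-sensitised E-to-Z isomerisation (Ir(ppy)3, 450 nm LEDs, KOt-Bu 20 mol %, THF, 0 °C) should then feed the Z isomer 12 into the irreversible cyclisation to 13. Irradiation is stopped at full conversion to limit photochemical opening of the pyran.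

Step 8. Hydroxide may add at C8a instead of C7 and open the pyran irreversibly to a vinylogous acid. The fallback replaces hydroxide attack by a fluoride-triggered fragmentation, sets out from 13 and returns at 14. Alkoxide exchange of 13 with sodium 2-(trimethylsilyl)ethoxide in 2-(trimethylsilyl)ethanol/THF should give (2R)-2,8,8-trimethyl-2-(4-methylpent-3-en-1-yl)-7-[2-(trimethylsilyl)ethoxy]-2H-chromen-5(8H)-one F5; exchange at C8a is undone by reclosure of the pyran, whereas exchange at C7 is productive. TBAF in THF at 0 °C should then cleave the silylethyl group to give 14 after buffering to pH 5.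

Further compounds
F1 | step 3 | ethyl (E)-3-ethoxy-4-methylpent-2-enoate | CCOC(=O)/C=C(/OCC)C(C)C
F2 | step 3 | (E)-1,5-diethoxy-6-methylhept-4-en-1-yn-3-one | CCOC#CC(=O)/C=C(/OCC)C(C)C
F3 | step 3 | 3,5-diethoxy-4,4-dimethylcyclohexa-2,5-dien-1-one | CCOC1=CC(=O)C=C(OCC)C1(C)C
F4 | step 6 | 3,5-diethoxy-2-[(1E,3R)-3-hydroxy-3,7-dimethylocta-1,6-dien-1-yl]-4,4-dimethylcyclohexa-2,5-dien-1-one | CCOC1=CC(=O)C(/C=C/[C@](C)(O)CCC=C(C)C)=C(OCC)C1(C)C
F5 | step 8 | (2R)-2,8,8-trimethyl-2-(4-methylpent-3-en-1-yl)-7-[2-(trimethylsilyl)ethoxy]-2H-chromen-5(8H)-one | C[Si](C)(C)CCOC1=CC(=O)C2=C(O[C@](C)(CCC=C(C)C)C=C2)C1(C)C
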